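**Strategy**

Everything rests on disconnecting the O1–C2 bond of the dihydrobenzofuran. C2 is benzylic to the electron-rich 3,4-dimethoxyphenyl ring and is the fifth atom counted from the phenol oxygen on C7a of ring A, so oxidation of its C–H bond lets that oxygen close the five-membered ring. One DDQ-mediated anodic dehydrogenation thus forms the O1–C2 bond, the dihydrofuran ring and the C2 stereocentre, trans to C3. The precursor is an open-chain (R)-2,3-diarylpropyl acetate whose ring A carries the free phenol, a methoxy group and a deactivating methyl ester; its single stereocentre is set by an Evans alkylation, and the ester is later homologated to the (E)-allylic alcohol.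

Key step: step 9

Remark: the target is taken as the trans-(2S,3R) enantiomer written in the SMILES; benzofuran numbering (O1, C2, C3, C3a, C7a) is used, ring A is the benzo ring, and zinc enolate 3 is taken from its commercial ethereal solution.

**Route**

Step 1
Reactants: 1 methyl 3-bromo-4-hydroxy-5-methoxybenzoate (methyl 5-bromovanillate)
Product: 2 methyl 4-(benzyloxy)-3-bromo-5-methoxybenzoate
Conditions: BnBr, K2CO3, DMF, 50 °C
Reagents that add atoms: benzyl bromide, BrCc1ccccc1
Why: Williamson etherification of the acidic, flanked phenol should be clean, and the benzyl ether masks the phenol through the enolate steps until it is removed by neutral hydrogenolysis.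

Step 2
Reactants: 2 methyl 4-(benzyloxy)-3-bromo-5-methoxybenzoate; 3 (2-tert-butoxy-2-oxoethyl)zinc chloride
Product: 4 methyl 4-(benzyloxy)-3-(2-tert-butoxy-2-oxoethyl)-5-methoxybenzoate
Conditions: Pd(dba)2 (2 mol %), Q-Phos (C5Ph5)Fe[C5H4P(t-Bu)2] (2 mol %), THF, rt to 50 °C
Reagents that add atoms: none
Why: Palladium-catalysed α-arylation of a zinc ester enolate (Reformatsky/Negishi-type coupling) is chosen because the nearly neutral zinc enolate tolerates the methyl benzoate, which a lithium ester enolate would attack in a Claisen condensation.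

Step 3
Reactants: 4 tert-butyl arylacetate
Product: 5 [2-(benzyloxy)-3-methoxy-5-(methoxycarbonyl)phenyl]acetic acid
Conditions: TFA/CH2Cl2 (1:3), 0 °C to rt
Reagents that add atoms: none
Why: Acidolysis of the tert-butyl ester through the tert-butyl cation (lost as isobutene) should leave the methyl ester and the aryl benzyl ether untouched.

Step 4
Reactants: 5 arylacetic acid; 6 (4R)-4-benzyl-1,3-oxazolidin-2-one
Product: 8 methyl 4-(benzyloxy)-3-{2-[(4R)-4-benzyl-2-oxo-1,3-oxazolidin-3-yl]-2-oxoethyl}-5-methoxybenzoate, via mixed pivalic anhydride 7 (not isolated)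
Conditions: t-BuCOCl, Et3N, THF, −20 °C; then LiCl, 6, −20 °C to rt
Reagents that add atoms: none
Why: N-acylation of the Evans auxiliary through the mixed pivalic anhydride should be selective because the hindered pivaloyl carbonyl steers the LiCl-activated oxazolidinone to the arylacetyl carbonyl.

Step 5
Reactants: 8 N-arylacetyl oxazolidinone; 9 3,4-dimethoxybenzyl bromide
Product: 11 methyl 4-(benzyloxy)-3-{(2R)-1-[(4R)-4-benzyl-2-oxo-1,3-oxazolidin-3-yl]-3-(3,4-dimethoxyphenyl)-1-oxopropan-2-yl}-5-methoxybenzoate, via sodium Z-enolate 10 (not isolated)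
Conditions: NaN(SiMe3)2 (1.1 equiv), THF, −78 °C; then 9, −78 to −40 °C
Reagents that add atoms: none
Why: In this Evans auxiliary alkylation the chelated Z-enolate should be attacked by the reactive benzylic bromide on the face opposite the C4 benzyl group of the (R)-auxiliary, which sets the (R) centre that becomes C3, while allylic strain in the product keeps its acidic α-aryl proton from being removed again.

Step 6
Reactants: 11 alkylated imide
Product: 12 methyl 4-(benzyloxy)-3-[(2R)-1-(3,4-dimethoxyphenyl)-3-hydroxypropan-2-yl]-5-methoxybenzoate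
Conditions: NaBH4, THF/H2O (4:1), 0 °C to rt
Reagents that add atoms: none
Why: Borohydride reductive cleavage of the N-acyl oxazolidinone should occur at the activated exocyclic imide carbonyl much faster than at the methyl benzoate and without touching the stereocentre, and the auxiliary is recovered.

Step 7
Reactants: 12 primary alcohol
Product: 13 methyl 3-[(2R)-1-acetoxy-3-(3,4-dimethoxyphenyl)propan-2-yl]-4-(benzyloxy)-5-methoxybenzoate
Conditions: Ac2O, pyridine, DMAP (cat.), CH2Cl2, rt
Reagents that add atoms: acetic anhydride, CC(=O)OC(C)=O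
Why: DMAP-catalysed acetylation of the only free hydroxyl group is routine, and the acetate keeps that oxygen from competing as a nucleophile in the key step and falls off later in the same hydride step that reduces the ring A ester.

Step 8
Reactants: 13 benzyl ether acetate
Product: 14 methyl 3-[(2R)-1-acetoxy-3-(3,4-dimethoxyphenyl)propan-2-yl]-4-hydroxy-5-methoxybenzoate
Conditions: H2 (1 atm), Pd/C (10 wt %), EtOAc, rt
Reagents that add atoms: none
Why: Hydrogenolysis of the aryl benzyl ether frees the phenol nucleophile under neutral conditions that should leave both esters and the stereocentre, which carries no benzylic C–O bond, unchanged.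

Step 9
Reactants: 14 phenol acetate
Product: 16 methyl (2S,3R)-3-(acetoxymethyl)-2-(3,4-dimethoxyphenyl)-7-methoxy-2,3-dihydro-1-benzofuran-5-carboxylate, via C2 veratryl cation 15 (not isolated)
Conditions: undivided cell, graphite anode, Pt cathode, constant current (about 2.1 F/mol, stopped at full conversion of 14), DDQ (10 mol %), n-Bu4NPF6 (0.1 M), CH2Cl2/(CF3)2CHOH (HFIP) 4:1, rt
Reagents that add atoms: none
Why: DDQ, kept in its oxidised form at the anode, removes hydride (electron, proton, electron) from C2–H, the only C–H bond benzylic to the veratryl ring, to give the para-methoxy-stabilised cation 15, while the protons are discharged as H2 at the cathode. The phenol oxygen on C7a then adds to C2 in a 5-exo-trig closure that forms the O1–C2 bond and the dihydrofuran ring. The closest known reaction type is the DDQ-mediated dehydrogenative cyclisation of 2-hydroxy-1,3-diarylpropanes to flavans, together with anodic benzylic C–H etherification and lactonisation of electron-rich alkylarenes. The new C2 centre is controlled by the C3 centre already present: the ring closes so that the aryl group lies anti to the acetoxymethyl group, and because the benzylic ether can re-ionise in HFIP the more stable trans (2S,3R) isomer is also the thermodynamic one. The step needs oxidation of the veratryl ring in preference to the phenol ring, which the C5 ester on ring A secures by raising the potential of that ring, and it must stop before dehydrogenation to the benzofuran, which the limited charge and low mediator loading are meant to ensure.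

Step 10
Reactants: 16 dihydrobenzofuran diester
Product: 17 [(2S,3R)-2-(3,4-dimethoxyphenyl)-7-methoxy-2,3-dihydro-1-benzofuran-3,5-diyl]dimethanol
Conditions: i-Bu2AlH (6 equiv), CH2Cl2, −78 to 0 °C; aq. potassium sodium tartrate
Reagents that add atoms: none
Why: Hydride reduction should convert the methyl benzoate into the benzylic alcohol and cleave the acetate in one operation, the cyclic benzylic ether and both stereocentres being inert to the hydride at low temperature.

Step 11
Reactants: 17 diol; 18 ethyl (triphenylphosphoranylidene)acetate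
Product: 20 ethyl (2E)-3-[(2S,3R)-2-(3,4-dimethoxyphenyl)-3-(hydroxymethyl)-7-methoxy-2,3-dihydro-1-benzofuran-5-yl]prop-2-enoate, via aldehyde 19 (not isolated)
Conditions: activated MnO2 (10 equiv), 18 (1.3 equiv), CH2Cl2, rt
Reagents that add atoms: none
Why: In this one-pot oxidation/Wittig olefination MnO2 should oxidise only the benzylic alcohol, and the stabilised ylide traps the aldehyde as it forms to give the (E)-enoate, the aliphatic primary alcohol being left alone at room temperature.

Step 12
Reactants: 20 (E)-enoate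
Product: 21 hierochin B, (2E)-3-[(2S,3R)-2-(3,4-dimethoxyphenyl)-3-(hydroxymethyl)-7-methoxy-2,3-dihydro-1-benzofuran-5-yl]prop-2-en-1-ol
Conditions: i-Bu2AlH (4 equiv), CH2Cl2, −78 °C; aq. potassium sodium tartrate
Reagents that add atoms: none
Why: 1,2-Reduction of the α,β-unsaturated ester by i-Bu2AlH should give the allylic alcohol with the alkene geometry and both ring stereocentres unchanged, the extra hydride covering the free hydroxyl group.

**Compound list**

1 | methyl 3-bromo-4-hydroxy-5-methoxybenzoate (methyl 5-bromovanillate) | COC(=O)c1cc(Br)c(O)c(OC)c1 | starting material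
2 | methyl 4-(benzyloxy)-3-bromo-5-methoxybenzoate | COC(=O)c1cc(Br)c(OCc2ccccc2)c(OC)c1 | intermediate
3 | (2-tert-butoxy-2-oxoethyl)zinc chloride | CC(C)(C)OC(=O)C[Zn]Cl | starting material
4 | methyl 4-(benzyloxy)-3-(2-tert-butoxy-2-oxoethyl)-5-methoxybenzoate | COC(=O)c1cc(OC)c(OCc2ccccc2)c(CC(=O)OC(C)(C)C)c1 | intermediate
5 | [2-(benzyloxy)-3-methoxy-5-(methoxycarbonyl)phenyl]acetic acid | COC(=O)c1cc(OC)c(OCc2ccccc2)c(CC(=O)O)c1 | intermediate
6 | (4R)-4-benzyl-1,3-oxazolidin-2-one | O=C1N[C@H](Cc2ccccc2)CO1 | starting material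
7 | mixed pivalic anhydride of 5, [2-(benzyloxy)-3-methoxy-5-(methoxycarbonyl)phenyl]acetic 2,2-dimethylpropanoic anhydride | COC(=O)c1cc(OC)c(OCc2ccccc2)c(CC(=O)OC(=O)C(C)(C)C)c1 | intermediate (not isolated)
8 | methyl 4-(benzyloxy)-3-{2-[(4R)-4-benzyl-2-oxo-1,3-oxazolidin-3-yl]-2-oxoethyl}-5-methoxybenzoate | COC(=O)c1cc(OC)c(OCc2ccccc2)c(CC(=O)N2C(=O)OC[C@H]2Cc2ccccc2)c1 | intermediate
9 | 3,4-dimethoxybenzyl bromide, 4-(bromomethyl)-1,2-dimethoxybenzene | COc1ccc(CBr)cc1OC | starting material
10 | sodium (Z)-enolate of 8 | COC(=O)c1cc(OC)c(OCc2ccccc2)c(/C=C(\[O-])N2C(=O)OC[C@H]2Cc2ccccc2)c1.[Na+] | intermediate (not isolated)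
11 | methyl 4-(benzyloxy)-3-{(2R)-1-[(4R)-4-benzyl-2-oxo-1,3-oxazolidin-3-yl]-3-(3,4-dimethoxyphenyl)-1-oxopropan-2-yl}-5-methoxybenzoate | COC(=O)c1cc(OC)c(OCc2ccccc2)c([C@@H](Cc2ccc(OC)c(OC)c2)C(=O)N2C(=O)OC[C@H]2Cc2ccccc2)c1 | intermediate
12 | methyl 4-(benzyloxy)-3-[(2R)-1-(3,4-dimethoxyphenyl)-3-hydroxypropan-2-yl]-5-methoxybenzoate | COC(=O)c1cc(OC)c(OCc2ccccc2)c([C@@H](Cc2ccc(OC)c(OC)c2)CO)c1 | intermediate
13 | methyl 3-[(2R)-1-acetoxy-3-(3,4-dimethoxyphenyl)propan-2-yl]-4-(benzyloxy)-5-methoxybenzoate | COC(=O)c1cc(OC)c(OCc2ccccc2)c([C@@H](Cc2ccc(OC)c(OC)c2)COC(C)=O)c1 | intermediate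
14 | methyl 3-[(2R)-1-acetoxy-3-(3,4-dimethoxyphenyl)propan-2-yl]-4-hydroxy-5-methoxybenzoate (precursor of the key step) | COC(=O)c1cc(OC)c(O)c([C@@H](Cc2ccc(OC)c(OC)c2)COC(C)=O)c1 | intermediate
15 | C2 veratryl cation derived from 14 by loss of hydride from the benzylic CH2 | COC(=O)c1cc(OC)c(O)c([C@@H]([CH+]c2ccc(OC)c(OC)c2)COC(C)=O)c1 | intermediate (not isolated)
16 | methyl (2S,3R)-3-(acetoxymethyl)-2-(3,4-dimethoxyphenyl)-7-methoxy-2,3-dihydro-1-benzofuran-5-carboxylate (product of the key step) | COc1ccc([C@H]2Oc3c(OC)cc(C(=O)OC)cc3[C@@H]2COC(C)=O)cc1OC | intermediate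
17 | [(2S,3R)-2-(3,4-dimethoxyphenyl)-7-methoxy-2,3-dihydro-1-benzofuran-3,5-diyl]dimethanol | COc1ccc([C@H]2Oc3c(OC)cc(CO)cc3[C@@H]2CO)cc1OC | intermediate
18 | ethyl (triphenylphosphoranylidene)acetate | CCOC(=O)C=P(c1ccccc1)(c1ccccc1)c1ccccc1 | starting material
19 | (2S,3R)-2-(3,4-dimethoxyphenyl)-3-(hydroxymethyl)-7-methoxy-2,3-dihydro-1-benzofuran-5-carbaldehyde | COc1ccc([C@H]2Oc3c(OC)cc(C=O)cc3[C@@H]2CO)cc1OC | intermediate (not isolated)
20 | ethyl (2E)-3-[(2S,3R)-2-(3,4-dimethoxyphenyl)-3-(hydroxymethyl)-7-methoxy-2,3-dihydro-1-benzofuran-5-yl]prop-2-enoate | COc1ccc([C@H]2Oc3c(OC)cc(/C=C/C(=O)OCC)cc3[C@@H]2CO)cc1OC | intermediate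
21 | hierochin B, (2E)-3-[(2S,3R)-2-(3,4-dimethoxyphenyl)-3-(hydroxymethyl)-7-methoxy-2,3-dihydro-1-benzofuran-5-yl]prop-2-en-1-ol | COc1ccc([C@H]2Oc3c(OC)cc(/C=C/CO)cc3[C@@H]2CO)cc1OC | target

**Step count and risks**

Total step count: 12. Longest linear sequence: 12 steps (1 to 21).

Steps most likely to fail:

Step 9. The oxidation may start at the phenol ring instead of the veratryl ring, the cation may lose the C3 proton to give a stilbene, or the product may be dehydrogenated further to the benzofuran. The fallback sets out from acid 5 and comes back at diol 17; it closes the O1–C2 bond without an oxidant, by ionising a benzylic alcohol. Acid 5 is joined (t-BuCOCl, Et3N, LiCl, through 7) to (4S)-4-benzyl-1,3-oxazolidin-2-one to give methyl 4-(benzyloxy)-3-{2-[(4S)-4-benzyl-2-oxo-1,3-oxazolidin-3-yl]-2-oxoethyl}-5-methoxybenzoate F1. The antipodal auxiliary is needed because the boron aldol reaction uses the enolate face opposite to that of the chelated alkylation. A Bu2BOTf/i-Pr2NEt syn-aldol addition to 3,4-dimethoxybenzaldehyde should give methyl 4-(benzyloxy)-3-{(2S,3S)-1-[(4S)-4-benzyl-2-oxo-1,3-oxazolidin-3-yl]-3-(3,4-dimethoxyphenyl)-3-hydroxy-1-oxopropan-2-yl}-5-methoxybenzoate F2. NaBH4 in THF/H2O removes the auxiliary to give methyl 4-(benzyloxy)-3-[(1S,2R)-1-(3,4-dimethoxyphenyl)-1,3-dihydroxypropan-2-yl]-5-methoxybenzoate F3. Hydrogenolysis (H2, Pd/C, EtOAc) gives methyl 3-[(1S,2R)-1-(3,4-dimethoxyphenyl)-1,3-dihydroxypropan-2-yl]-4-hydroxy-5-methoxybenzoate F4. BF3·OEt2 in CH2Cl2 at 0 °C ionises the veratryl alcohol, and the phenol closes the ring under thermodynamic control to methyl (2S,3R)-2-(3,4-dimethoxyphenyl)-3-(hydroxymethyl)-7-methoxy-2,3-dihydro-1-benzofuran-5-carboxylate F5. Reduction with i-Bu2AlH as in step 10 then gives diol 17.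

Step 5. Facial selectivity in the enolate alkylation may be incomplete, or the doubly activated α-aryl centre may epimerise under the basic conditions of the alkylation or of the auxiliary removal in step 6. The fallback sets out from acid 5 and comes back at alcohol 12; it sets the centre by hydrogenation instead of enolate alkylation. Perkin condensation of 5 with 3,4-dimethoxybenzaldehyde (Ac2O, Et3N, 110 °C) should give (2E)-2-[2-(benzyloxy)-3-methoxy-5-(methoxycarbonyl)phenyl]-3-(3,4-dimethoxyphenyl)prop-2-enoic acid F6. Asymmetric hydrogenation with a Ru(OAc)2(BINAP) catalyst, using the ligand antipode that delivers the (R)-acid (to be fixed on a test scale), gives (2R)-2-[2-(benzyloxy)-3-methoxy-5-(methoxycarbonyl)phenyl]-3-(3,4-dimethoxyphenyl)propanoic acid F7; the benzyl ether is not cleaved by the homogeneous catalyst. BH3·THF then reduces the carboxylic acid in the presence of the methyl ester to alcohol 12.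

Step 2. Oxidative addition or transmetalation at the ortho-benzyloxy bromide may be slow, so that protodebromination or decomposition of the zinc enolate takes over. The fallback sets out from bromide 2 and comes back at acid 5, bypassing step 3; it brings in the two-carbon arm as an allyl group and cuts it down. Stille coupling of 2 with allyltributylstannane (Pd(PPh3)4, DMF, 90 °C) should give methyl 4-(benzyloxy)-3-methoxy-5-(prop-2-en-1-yl)benzoate F8. Lemieux–Johnson cleavage (OsO4 cat., NaIO4, 2,6-lutidine, dioxane/H2O) gives methyl 4-(benzyloxy)-3-methoxy-5-(2-oxoethyl)benzoate F9. Pinnick oxidation (NaClO2, NaH2PO4, 2-methylbut-2-ene, t-BuOH/H2O) gives acid 5.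

Further compounds
F1 | step 9 | methyl 4-(benzyloxy)-3-{2-[(4S)-4-benzyl-2-oxo-1,3-oxazolidin-3-yl]-2-oxoethyl}-5-methoxybenzoate | COC(=O)c1cc(OC)c(OCc2ccccc2)c(CC(=O)N2C(=O)OC[C@@H]2Cc2ccccc2)c1
F2 | step 9 | methyl 4-(benzyloxy)-3-{(2S,3S)-1-[(4S)-4-benzyl-2-oxo-1,3-oxazolidin-3-yl]-3-(3,4-dimethoxyphenyl)-3-hydroxy-1-oxopropan-2-yl}-5-methoxybenzoate | COC(=O)c1cc(OC)c(OCc2ccccc2)c([C@@H]([C@H](O)c2ccc(OC)c(OC)c2)C(=O)N2C(=O)OC[C@@H]2Cc2ccccc2)c1
F3 | step 9 | methyl 4-(benzyloxy)-3-[(1S,2R)-1-(3,4-dimethoxyphenyl)-1,3-dihydroxypropan-2-yl]-5-methoxybenzoate | COC(=O)c1cc(OC)c(OCc2ccccc2)c([C@@H]([C@H](O)c2ccc(OC)c(OC)c2)CO)c1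
F4 | step 9 | methyl 3-[(1S,2R)-1-(3,4-dimethoxyphenyl)-1,3-dihydroxypropan-2-yl]-4-hydroxy-5-methoxybenzoate | COC(=O)c1cc(OC)c(O)c([C@@H]([C@H](O)c2ccc(OC)c(OC)c2)CO)c1
F5 | step 9 | methyl (2S,3R)-2-(3,4-dimethoxyphenyl)-3-(hydroxymethyl)-7-methoxy-2,3-dihydro-1-benzofuran-5-carboxylate | COc1ccc([C@H]2Oc3c(OC)cc(C(=O)OC)cc3[C@@H]2CO)cc1OC
F6 | step 5 | (2E)-2-[2-(benzyloxy)-3-methoxy-5-(methoxycarbonyl)phenyl]-3-(3,4-dimethoxyphenyl)prop-2-enoic acid | COC(=O)c1cc(OC)c(OCc2ccccc2)c(/C(=C\c2ccc(OC)c(OC)c2)C(=O)O)c1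
F7 | step 5 | (2R)-2-[2-(benzyloxy)-3-methoxy-5-(methoxycarbonyl)phenyl]-3-(3,4-dimethoxyphenyl)propanoic acid | COC(=O)c1cc(OC)c(OCc2ccccc2)c([C@@H](Cc2ccc(OC)c(OC)c2)C(=O)O)c1
F8 | step 2 | methyl 4-(benzyloxy)-3-methoxy-5-(prop-2-en-1-yl)benzoate | COC(=O)c1cc(OC)c(OCc2ccccc2)c(CC=C)c1
F9 | step 2 | methyl 4-(benzyloxy)-3-methoxy-5-(2-oxoethyl)benzoate | COC(=O)c1cc(OC)c(OCc2ccccc2)c(CC=O)c1
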